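Late in the two earlier runs, at 6.00 min, the larch run had used 65.3% of its solid substrate and the birch run 15.5% of its own. As amounts these are close, 11.8 mM against 11.5 mM, although birch was charged 4.11 times as heavily. So I took the solid in both runs to leave at a steady drain of 1.94 mM min⁻¹, which is zero order in solid.

in all of them: gas 2.5 mM (held)

| flask | solid substrate | remark | time |
|---|---|---|---|
| larch | 18 mM | run made earlier |  |
| birch | 74 mM | run made earlier |  |
| flask | 37 mM |  | 8.0 min |

| run | time / min | target / % | dissolved substrate / % | solid substrate / % |
|---|---|---|---|---|
| larch | 0.500 | 3.3 | 1.0 | 93.9 |
| larch | 1.33 | 9.6 | 0.3 | 86.8 |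
| larch | 3.00 | 22.5 | 1.5 | 68.7 |
| larch | 6.00 | 35.8 | 2.2 | 34.7 |
| birch | 0.833 | 2.3 | 0.1 | 97.6 |
| birch | 2.50 | 4.7 | 1.4 | 92.4 |
| birch | 4.00 | 6.0 | 0.3 | 90.3 |
| birch | 6.00 | 9.2 | 0 | 84.5 |

(scatter of a reading: 1 percentage point)

- as a solid, counted per litre of solution: solid substrate
- at the start none of the solid substrate is in solution
- at the start none of the gas is in solution
- dissolved substrate means what is dissolved; the solid is not counted in it

- east: doubling the saturation concentration of gas, all else as stated
- south: doubling the dissolution coefficient of the solid substrate, all else as stated
- north: doubling the transfer coefficient of the gas, all else as stated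
- north-west: doubling the solubility of the solid substrate, all else as stated

1. amount of target at 8.0 min, in percent of the solid substrate charged
2. concentration of dissolved substrate in solution at 2.0 min, in percent of saturation
3. the change that raises the amount of target at 8.0 min, in percent of the solid substrate charged most ("none" if none brings more than 2 percentage points) (east / south / north / north-west / none)
4. amount of target at 8.0 min, in percent of the solid substrate charged, after north-west

For the flask, dividing the charge by the drain gave 19.1 min. I called this the clearing time, the charge over the drain, and elapsed time over clearing time is the fraction used. By 8.0 min that made 41.8%.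

Not all of the used fraction stood as target: larch held 35.8% and birch 9.2%. My first answer, target equal to used, was therefore too high. I let the gap grow with the target standing, as a loss constant times time times target. Setting target equal to used minus that loss and solving for target gives target as used divided by one plus constant times time. Larch read 0.137 min⁻¹ and birch 0.114 min⁻¹, with mean 0.126 min⁻¹. For the flask my reckoning came to 20.9%, half of what was used.

The forecast gave 19.5% of target, 97% of saturation, north-west as the best change and 38% after north-west, holding that “the solution probably sits at saturation”.

The flask gave 20.5% of target, dissolved substrate at 1.11% of saturation at 2.0 min, east as the best change with 7.3 percentage points, and 25.4% after north-west.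

    solid substrate ⇌ dissolved substrate, rate k1*(cs1 - [dissolved substrate]) while solid is left; crystals form when [dissolved substrate] > cs1 (solubility = 23.0 mM, k = 0.0850 min⁻¹)
    dissolved substrate + partner → target (k = 3000 M⁻¹ min⁻¹)
    dissolved substrate + target → side product (k = 500 M⁻¹ min⁻¹)
    gas ⇌ partner, rate k4*(csat - [partner]) (kL = 3.90 min⁻¹)

At 8.00 min the flask's solid substrate stood at 58.2%, so 41.8% was used, against the 41.8% from its clearing time. The neighbour charged with 22 mM has a clearing time of 11.4 min, which reckons to 29.8% of solid and 34.9% of target at 8.0 min. That neighbour held 29.6% of solid substrate and 34.4% of target.

(The numbers in the tables were computed for an exercise; noise was put on by code.)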